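70.0% is the number to carry for this flask: it is the surviving share s, the fraction of the free monomer charged that remains once each protic impurity has quenched one free monomer, so s is one minus the impurity charge over the monomer charge.

| flask | free monomer | protic impurity | pre-initiator | remark | time |
|---|---|---|---|---|---|
| Saturday's | 0.36 M | 0.159 M | 27 mM | run made earlier |  |
| Tuesday's | 0.80 M | 0.159 M | 27 mM | run made earlier |  |
| Monday's | 0.53 M | 0.159 M | 40 mM | run made earlier |  |
| flask | 0.53 M | 0.159 M | 27 mM |  | 20 h |

| run | time / h | monomer in chains / % | free monomer / % |
|---|---|---|---|
| Saturday's | 3.00 | 7.8 | 51.0 |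
| Saturday's | 8.00 | 37.3 | 17.1 |
| Saturday's | 15.0 | 53.4 | 3.4 |
| Saturday's | 25.0 | 54.8 | 0.4 |
| Tuesday's | 3.00 | 16.1 | 63.2 |
| Tuesday's | 8.00 | 63.0 | 16.6 |
| Tuesday's | 15.0 | 78.2 | 0 |
| Tuesday's | 25.0 | 81.8 | 0.7 |
| Monday's | 6.00 | 47.7 | 23.1 |
| Monday's | 12.0 | 69.4 | 2.2 |
| Monday's | 20.0 | 70.4 | 0 |
| Monday's | 25.0 | 70.2 | 0.6 |

(each reading ± 1 percentage point)

- the average divides the monomer in chains by the number of chains begun, living and dead together
- reactions considered so far: pre-initiator -> initiator; protic impurity + free monomer -> quenched substrate; free monomer + initiator -> living end + monomer in chains; free monomer + living end -> monomer in chains + living end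
- the earlier runs do not show the number of chains; that part of a forecast is a guess

1. average number of monomer units in a chain (chains begun, living or dead) at 20 h
2. part of the free monomer that has reacted at 20 h

Watch the first hours, and count what is left. The protic impurity is the limiting reagent of the quench, since its 0.159 M is less than the 0.53 M of free monomer. In Tuesday's run at 3.00 h, free monomer and monomer in chains already add up to 79.3%, against that run's own s of 80.1%, and more has been quenched than has entered chains.

In the middle, chains take over. Saturday's free monomer reads 17.1% at 8.00 h and 3.4% at 15.0 h, a pace of 0.231 h⁻¹ at the same pre-initiator charge as this flask. Carried on to 20 h at that pace and scaled from Saturday's s to this flask's s, my reckoning leaves about 1.34% free in this flask.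

At the end, chains should hold s: Monday's last reading is 70.2% and Saturday's is 54.8%, against 55.8% for Saturday's s. So you expect 0.371 M in chains in this flask. If all 27 mM of pre-initiator begins chains, dp, the monomer units per chain begun, is 13.7, and fewer chains raise it. How many begin is a guess.

The forecast gives dp 14.5 (range 12.5 to 22) and c 98.9% (range 97.5% to 99.8%), saying “This is a guess, and incomplete initiation would raise it”. The flask gives dp 20.0 and c 99.8%.

    pre-initiator → initiator (k = 0.00289 min⁻¹)
    protic impurity + free monomer → quenched substrate (k = 0.0986 M⁻¹ min⁻¹)
    free monomer + initiator → living end + monomer in chains (k = 0.0341 M⁻¹ min⁻¹)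
    free monomer + living end → monomer in chains + living end, rate k4*[living end]*[free monomer] (k = 0.326 M⁻¹ min⁻¹)

At 20.0 h the flask holds 69.8% in chains and 0.233% still free, which together make s, and 0.0185 M of living ends, fewer than the pre-initiator charged, with 0.00770 M as initiator and 3.12% of its charge still pre-initiator; 0.371 M over those ends gives 20.1. Read the same flask at 5.0 h and s holds again: free monomer 39.8% and monomer in chains 30.2% add up to 70.0%. There 56.9% of the surviving share is still free monomer, and c stands at 60.2%.

The readings were computed for substances that don't exist, and the scatter is random.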